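**Retrosynthetic overview**
1. The target comes from the ring-closed 8-epi alcohol by Mitsunobu esterification with angelic acid (inversion at C8) and desilylation.
2. Key disconnection C7–C8: an intramolecular CrCl2 allylation in which C7, the β-carbon of a 3-(bromomethyl)butenolide and normally an acceptor carbon, attacks the C8 aldehyde as a homoenolate-type nucleophile. This closes the ten-membered carbocycle, creates the α-methylene lactone and sets C7 and C8.
3. The bromomethylbutenolide comes from a C6 allylic alcohol and 2-(bromomethyl)acrylic acid (esterification, ring-closing metathesis); C6 comes from a catalytic asymmetric vinylation; the C8 aldehyde comes from a prenyl group.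
4. The furanone comes from gold-catalysed 5-endo cyclisation of an α′-hydroxy ynone, made from an alkyne (C4 by organocatalytic hydroxymethylation) and a dioxolanone from (R)-lactic acid (C10 by Seebach alkylation).
5. Ring order: furanone, then butenolide, then the carbocycle (nine-membered oxa-bridged ring) together with the α-methylene-γ-lactone.

Assumption: 4,4-dimethoxybutanal is bought as a catalogue chemical (otherwise it is one i-Bu2AlH reduction from methyl 4,4-dimethoxybutanoate).
Atom labels C1–C15 are the germacrane labels of the target: C1 ketone, C2=C3 enol ether, C4 bearing C15H2OH, C6 lactone carbinol, C7, C8 ester carbinol, C10 quaternary carbon with C14H3, C11=C13 methylene, C12 lactone carbonyl.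

**Step 1**
Reactants: 1 (R)-lactic acid; 2 pivalaldehyde
Product: 3 (2R,5R)-2-tert-butyl-5-methyl-1,3-dioxolan-4-one
Conditions: t-BuCHO, TsOH·H2O (cat.), H2SO4 (cat.), pentane, reflux, Dean–Stark; recrystallised from pentane at −78 °C
Reagents that add atoms: pivalaldehyde (2), CC(C)(C)C=O
Why: Seebach acetalisation of an α-hydroxy acid; the cis acetal is the thermodynamic, crystalline isomer, so the lactate centre fixes the new acetal centre (2R) that later relays the chirality.

**Step 2**
Reactants: 3 (2R,5R)-2-tert-butyl-5-methyl-1,3-dioxolan-4-one; 4 prenyl bromide (1-bromo-3-methylbut-2-ene)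
Product: 6 (2R,5S)-2-tert-butyl-5-methyl-5-(3-methylbut-2-en-1-yl)-1,3-dioxolan-4-one, via lithium enolate 5 (not isolated)
Conditions: LiN(iPr)2, THF, −78 °C; then 4, −78 → −30 °C
Reagents that add atoms: prenyl bromide (4), CC(C)=CCBr
Why: Enolate alkylation with self-regeneration of the stereocentre; the planar enolate is attacked anti to the tert-butyl group, rebuilding C5 as the (5S) quaternary centre that becomes C10 (10S).

**Step 3**
Reactants: 7 4,4-dimethoxybutanal; 8 formaldehyde
Product: 10 (2S)-2-{[(tert-butyldiphenylsilyl)oxy]methyl}-4,4-dimethoxybutanal, via β-hydroxy aldehyde 9 (not isolated)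
Conditions: 37% aq. HCHO, (R)-α,α-diphenylprolinol trimethylsilyl ether (10 mol%), pH 7 phosphate buffer, toluene, rt; organic layer dried, then TBDPSCl, imidazole, CH2Cl2, 0 °C
Reagents that add atoms: formaldehyde (8), C=O; tert-butyl(chloro)diphenylsilane, CC(C)(C)[Si](Cl)(c1ccccc1)c1ccccc1
Why: Enamine-catalysed cross-aldol (α-hydroxymethylation); formaldehyde enters the E-enamine on the face away from the CPh2OSiMe3 group, setting C4 as (S), and the labile aldol is silylated without isolation.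

**Step 4**
Reactants: 10 (2S)-2-{[(tert-butyldiphenylsilyl)oxy]methyl}-4,4-dimethoxybutanal
Product: 11 (3R)-3-{[(tert-butyldiphenylsilyl)oxy]methyl}-5,5-dimethoxypent-1-yne
Conditions: dimethyl (1-diazo-2-oxopropyl)phosphonate, K2CO3, MeOH, 0 °C → rt
Reagents that add atoms: dimethyl (1-diazo-2-oxopropyl)phosphonate, CC(=O)C(=[N+]=[N-])P(=O)(OC)OC
Why: Ohira–Bestmann (Seyferth–Gilbert) homologation, mild enough for α-branched β-silyloxy aldehydes; C4 keeps its geometry (the descriptor becomes R only because the CIP ranking changes).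

**Step 5**
Reactants: 11 (3R)-3-{[(tert-butyldiphenylsilyl)oxy]methyl}-5,5-dimethoxypent-1-yne; 6 (2R,5S)-2-tert-butyl-5-methyl-5-(3-methylbut-2-en-1-yl)-1,3-dioxolan-4-one
Product: 14 (5S,9R)-9-{[(tert-butyldiphenylsilyl)oxy]methyl}-5-hydroxy-11,11-dimethoxy-2,5-dimethylundec-2-en-7-yn-6-one, via lithium acetylide 12 (not isolated), via lithium hemiketal alkoxide 13 (not isolated)
Conditions: n-BuLi, THF, −78 °C; then 6, −78 °C; AcOH, −78 °C → rt
Reagents that add atoms: none
Why: Acetylide C-acylation by a lactone-type (acylal) carbonyl; the tetrahedral alkoxide 13 persists until protonation, so only one acetylide adds, and it then sheds pivalaldehyde to free the tertiary C10 alcohol without touching a stereocentre.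

**Step 6**
Reactants: 14 (5S,9R)-9-{[(tert-butyldiphenylsilyl)oxy]methyl}-5-hydroxy-11,11-dimethoxy-2,5-dimethylundec-2-en-7-yn-6-one
Product: 16 (3S)-4-[(tert-butyldiphenylsilyl)oxy]-3-[(5S)-5-methyl-5-(3-methylbut-2-en-1-yl)-4-oxo-4,5-dihydrofuran-2-yl]butanal, via furanone dimethyl acetal 15 (not isolated)
Conditions: Ph3PAuNTf2 (2 mol%), toluene, rt; then THF, 1 M aq. HCl, rt
Reagents that add atoms: water, O
Why: 5-endo-dig hydroalkoxylation of the α′-hydroxy ynone catalysed by monovalent gold gives the 3(2H)-furanone (C10–O–C3 bond), and acid hydrolysis of the acetal then frees the C6 aldehyde; silyl ether and prenyl group are inert.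

**Step 7**
Reactants: 16 (3S)-4-[(tert-butyldiphenylsilyl)oxy]-3-[(5S)-5-methyl-5-(3-methylbut-2-en-1-yl)-4-oxo-4,5-dihydrofuran-2-yl]butanal
Product: 17 (2S)-5-[(2S,4R)-1-[(tert-butyldiphenylsilyl)oxy]-4-hydroxyhex-5-en-2-yl]-2-methyl-2-(3-methylbut-2-en-1-yl)furan-3(2H)-one
Conditions: Zn(CH=CH2)2 (pre-formed, salt-free, 2.5 equiv), (−)-3-exo-morpholinoisoborneol [(−)-MIB, 5 mol%], toluene/hexane, −20 → 0 °C; aqueous work-up
Reagents that add atoms: divinylzinc, C=C[Zn]C=C
Why: Amino-alcohol-catalysed enantioselective vinylzinc addition (Noyori–Oppolzer type); catalyst-controlled Si-face delivery sets C6 as (R) independently of the remote C4 centre, and the vinylogous-ester ketone is not attacked.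

**Step 8**
Reactants: 17 (2S)-5-[(2S,4R)-1-[(tert-butyldiphenylsilyl)oxy]-4-hydroxyhex-5-en-2-yl]-2-methyl-2-(3-methylbut-2-en-1-yl)furan-3(2H)-one; 18 2-(bromomethyl)acrylic acid
Product: 19 (3R,5S)-6-[(tert-butyldiphenylsilyl)oxy]-5-[(5S)-5-methyl-5-(3-methylbut-2-en-1-yl)-4-oxo-4,5-dihydrofuran-2-yl]hex-1-en-3-yl 2-(bromomethyl)prop-2-enoate
Conditions: 18, N,N′-diisopropylcarbodiimide, DMAP (5 mol%), CH2Cl2, 0 °C
Reagents that add atoms: 2-(bromomethyl)acrylic acid (18), C=C(CBr)C(=O)O
Why: Steglich esterification of the only free hydroxyl; the C6–O bond is not broken, so the configuration is retained.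

**Step 9**
Reactants: 19 (3R,5S)-6-[(tert-butyldiphenylsilyl)oxy]-5-[(5S)-5-methyl-5-(3-methylbut-2-en-1-yl)-4-oxo-4,5-dihydrofuran-2-yl]hex-1-en-3-yl 2-(bromomethyl)prop-2-enoate
Product: 20 (2S)-5-[(2S)-1-[(2R)-4-(bromomethyl)-5-oxo-2,5-dihydrofuran-2-yl]-3-[(tert-butyldiphenylsilyl)oxy]propan-2-yl]-2-methyl-2-(3-methylbut-2-en-1-yl)furan-3(2H)-one
Conditions: second-generation Hoveyda–Grubbs catalyst [RuCl2(H2IMes)(=CH-C6H4-2-OiPr), 5 mol%], toluene (5 mM), 80 °C
Reagents that add atoms: none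
Why: Ring-closing metathesis of the terminal allylic alkene onto the acrylate gives the five-membered butenolide with loss of ethene; the trisubstituted prenyl alkene and the furanone alkene do not take part.

**Step 10**
Reactants: 20 (2S)-5-[(2S)-1-[(2R)-4-(bromomethyl)-5-oxo-2,5-dihydrofuran-2-yl]-3-[(tert-butyldiphenylsilyl)oxy]propan-2-yl]-2-methyl-2-(3-methylbut-2-en-1-yl)furan-3(2H)-one
Product: 22 {(2S)-5-[(2S)-1-[(2R)-4-(bromomethyl)-5-oxo-2,5-dihydrofuran-2-yl]-3-[(tert-butyldiphenylsilyl)oxy]propan-2-yl]-2-methyl-3-oxo-2,3-dihydrofuran-2-yl}acetaldehyde, via prenyl diol 21 (not isolated)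
Conditions: OsO4 (2 mol%), NaIO4 (4 equiv), 2,6-lutidine, dioxane/H2O 3:1, rt; crude aldehyde used at once
Reagents that add atoms: sodium periodate, [Na+].[O-]I(=O)(=O)=O; osmium tetroxide (catalytic oxygen carrier), O=[Os](=O)(=O)=O
Why: Lemieux–Johnson oxidative cleavage; electrophilic OsO4 takes the only electron-rich alkene (prenyl) and spares the two conjugated, electron-poor ring alkenes, unmasking the C8 aldehyde under near-neutral conditions.

**Step 11 (key step)**
Reactants: 22 {(2S)-5-[(2S)-1-[(2R)-4-(bromomethyl)-5-oxo-2,5-dihydrofuran-2-yl]-3-[(tert-butyldiphenylsilyl)oxy]propan-2-yl]-2-methyl-3-oxo-2,3-dihydrofuran-2-yl}acetaldehyde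
Product: 24 (4S,6R,7R,8S,10S)-15-[(tert-butyldiphenylsilyl)oxy]-8-hydroxy-1-oxo-3,10-epoxygermacra-2,11(13)-dien-12,6-olide, via allylchromium 23 (not isolated)
Conditions: CrCl2 (6 equiv), THF, rt, 22 added by syringe pump over 10 h (final 2 mM); H2O quench
Reagents that add atoms: none
Why: Proposed new method: divalent chromium inserts into the allylic C–Br bond to give allylchromium 23, in which C7 (the butenolide β-carbon, normally a Michael-acceptor carbon) becomes the nucleophilic γ-terminus and adds to the C8 aldehyde carbon through a closed six-membered chair transition state with allylic transposition, forming the C11=C13 methylene, the α-methylene-γ-lactone and the ten-membered carbocycle at once; attack anti to the C5 chain on C6 gives the 6,7-trans lactone (same C7 geometry as the target, descriptor R here only through CIP ranking) and the ring-locked E-type allylmetal with C9 equatorial gives the 8S alcohol; the closest known reactions are intermolecular Zn-, In- or CrCl2-mediated Barbier additions of 3-(bromomethyl)furan-2(5H)-ones to aldehydes and CrCl2-mediated macrocyclising allylations (Nozaki–Hiyama type) used for germacranolides.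

**Step 12**
Reactants: 24 (4S,6R,7R,8S,10S)-15-[(tert-butyldiphenylsilyl)oxy]-8-hydroxy-1-oxo-3,10-epoxygermacra-2,11(13)-dien-12,6-olide; 25 angelic acid [(Z)-2-methylbut-2-enoic acid]
Product: 26 (4S,6R,7S,8R,10S)-8-[(Z)-2-methylbut-2-enoyloxy]-15-[(tert-butyldiphenylsilyl)oxy]-1-oxo-3,10-epoxygermacra-2,11(13)-dien-12,6-olide
Conditions: 25, PPh3, DIAD, toluene, 0 °C → rt
Reagents that add atoms: angelic acid (25), C/C=C(/C)C(=O)O
Why: Mitsunobu esterification; SN2 displacement of the C8 oxyphosphonium by angelate inverts C8 from S to R, and because the acid acts as a carboxylate nucleophile and not as an activated acyl donor the Z-alkene is not isomerised to tiglate.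

**Step 13**
Reactants: 26 (4S,6R,7S,8R,10S)-8-[(Z)-2-methylbut-2-enoyloxy]-15-[(tert-butyldiphenylsilyl)oxy]-1-oxo-3,10-epoxygermacra-2,11(13)-dien-12,6-olide
Product: 27 (4S,6R,7S,8R,10S)-8-[(Z)-2-methylbut-2-enoyloxy]-15-hydroxy-1-oxo-3,10-epoxygermacra-2,11(13)-dien-12,6-olide (target)
Conditions: HF·pyridine, pyridine/THF, 0 °C → rt
Reagents that add atoms: none
Why: Fluoride-induced Si–O cleavage under buffered conditions frees the primary C15 alcohol without touching the angelate, the α-methylene lactone or any stereocentre.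

**Compound list**
1 | (R)-lactic acid | C[C@@H](O)C(=O)O | starting material
2 | pivalaldehyde | CC(C)(C)C=O | starting material
3 | (2R,5R)-2-tert-butyl-5-methyl-1,3-dioxolan-4-one | C[C@H]1O[C@@H](C(C)(C)C)OC1=O | intermediate
4 | prenyl bromide | CC(C)=CCBr | starting material
5 | lithium enolate of 3 [lithium (2R)-2-tert-butyl-5-methyl-1,3-dioxol-4-olate] | CC1=C(O[Li])O[C@H](C(C)(C)C)O1 | intermediate
6 | (2R,5S)-2-tert-butyl-5-methyl-5-(3-methylbut-2-en-1-yl)-1,3-dioxolan-4-one | C[C@@]1(CC=C(C)C)O[C@@H](C(C)(C)C)OC1=O | intermediate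
7 | 4,4-dimethoxybutanal | COC(OC)CCC=O | starting material
8 | formaldehyde | C=O | starting material
9 | (2S)-2-(hydroxymethyl)-4,4-dimethoxybutanal | COC(OC)C[C@@H](CO)C=O | intermediate
10 | (2S)-2-{[(tert-butyldiphenylsilyl)oxy]methyl}-4,4-dimethoxybutanal | COC(OC)C[C@@H](CO[Si](c1ccccc1)(c1ccccc1)C(C)(C)C)C=O | intermediate
11 | (3R)-3-{[(tert-butyldiphenylsilyl)oxy]methyl}-5,5-dimethoxypent-1-yne | COC(OC)C[C@@H](CO[Si](c1ccccc1)(c1ccccc1)C(C)(C)C)C#C | intermediate
12 | lithium acetylide of 11 | COC(OC)C[C@@H](CO[Si](c1ccccc1)(c1ccccc1)C(C)(C)C)C#C[Li] | intermediate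
13 | lithium hemiketal alkoxide from 12 and 6 (both epimers at the new hemiketal carbon) | C[C@@]1(CC=C(C)C)O[C@@H](C(C)(C)C)OC1(O[Li])C#C[C@H](CO[Si](c2ccccc2)(c2ccccc2)C(C)(C)C)CC(OC)OC | intermediate
14 | (5S,9R)-9-{[(tert-butyldiphenylsilyl)oxy]methyl}-5-hydroxy-11,11-dimethoxy-2,5-dimethylundec-2-en-7-yn-6-one | CC(C)=CC[C@](C)(O)C(=O)C#C[C@H](CO[Si](c1ccccc1)(c1ccccc1)C(C)(C)C)CC(OC)OC | intermediate
15 | (2S)-5-[(2S)-1-[(tert-butyldiphenylsilyl)oxy]-4,4-dimethoxybutan-2-yl]-2-methyl-2-(3-methylbut-2-en-1-yl)furan-3(2H)-one | CC(C)=CC[C@]1(C)OC(=CC1=O)[C@H](CO[Si](c2ccccc2)(c2ccccc2)C(C)(C)C)CC(OC)OC | intermediate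
16 | (3S)-4-[(tert-butyldiphenylsilyl)oxy]-3-[(5S)-5-methyl-5-(3-methylbut-2-en-1-yl)-4-oxo-4,5-dihydrofuran-2-yl]butanal | CC(C)=CC[C@]1(C)OC(=CC1=O)[C@H](CO[Si](c2ccccc2)(c2ccccc2)C(C)(C)C)CC=O | intermediate
17 | (2S)-5-[(2S,4R)-1-[(tert-butyldiphenylsilyl)oxy]-4-hydroxyhex-5-en-2-yl]-2-methyl-2-(3-methylbut-2-en-1-yl)furan-3(2H)-one | CC(C)=CC[C@]1(C)OC(=CC1=O)[C@H](CO[Si](c2ccccc2)(c2ccccc2)C(C)(C)C)C[C@@H](O)C=C | intermediate
18 | 2-(bromomethyl)acrylic acid | C=C(CBr)C(=O)O | starting material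
19 | (3R,5S)-6-[(tert-butyldiphenylsilyl)oxy]-5-[(5S)-5-methyl-5-(3-methylbut-2-en-1-yl)-4-oxo-4,5-dihydrofuran-2-yl]hex-1-en-3-yl 2-(bromomethyl)prop-2-enoate | CC(C)=CC[C@]1(C)OC(=CC1=O)[C@H](CO[Si](c2ccccc2)(c2ccccc2)C(C)(C)C)C[C@@H](OC(=O)C(=C)CBr)C=C | intermediate
20 | (2S)-5-[(2S)-1-[(2R)-4-(bromomethyl)-5-oxo-2,5-dihydrofuran-2-yl]-3-[(tert-butyldiphenylsilyl)oxy]propan-2-yl]-2-methyl-2-(3-methylbut-2-en-1-yl)furan-3(2H)-one | CC(C)=CC[C@]1(C)OC(=CC1=O)[C@H](CO[Si](c2ccccc2)(c2ccccc2)C(C)(C)C)C[C@H]3OC(=O)C(CBr)=C3 | intermediate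
21 | vicinal diol from the prenyl alkene of 20 [2-(2,3-dihydroxy-3-methylbutyl) analogue, both carbinol epimers] | CC(C)(O)C(O)C[C@]1(C)OC(=CC1=O)[C@H](CO[Si](c2ccccc2)(c2ccccc2)C(C)(C)C)C[C@H]3OC(=O)C(CBr)=C3 | intermediate
22 | {(2S)-5-[(2S)-1-[(2R)-4-(bromomethyl)-5-oxo-2,5-dihydrofuran-2-yl]-3-[(tert-butyldiphenylsilyl)oxy]propan-2-yl]-2-methyl-3-oxo-2,3-dihydrofuran-2-yl}acetaldehyde | O=CC[C@]1(C)OC(=CC1=O)[C@H](CO[Si](c2ccccc2)(c2ccccc2)C(C)(C)C)C[C@H]3OC(=O)C(CBr)=C3 | intermediate
23 | allylchromium dichloride from 22 (CrCl2 unit on C13) | O=CC[C@]1(C)OC(=CC1=O)[C@H](CO[Si](c2ccccc2)(c2ccccc2)C(C)(C)C)C[C@H]3OC(=O)C(C[Cr](Cl)Cl)=C3 | intermediate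
24 | (4S,6R,7R,8S,10S)-15-[(tert-butyldiphenylsilyl)oxy]-8-hydroxy-1-oxo-3,10-epoxygermacra-2,11(13)-dien-12,6-olide | C=C1C(=O)O[C@@H]2C[C@@H](CO[Si](c4ccccc4)(c4ccccc4)C(C)(C)C)C3=CC(=O)[C@](C)(C[C@H](O)[C@@H]12)O3 | intermediate
25 | angelic acid | C/C=C(/C)C(=O)O | starting material
26 | (4S,6R,7S,8R,10S)-8-[(Z)-2-methylbut-2-enoyloxy]-15-[(tert-butyldiphenylsilyl)oxy]-1-oxo-3,10-epoxygermacra-2,11(13)-dien-12,6-olide | C=C1C(=O)O[C@@H]2C[C@@H](CO[Si](c4ccccc4)(c4ccccc4)C(C)(C)C)C3=CC(=O)[C@](C)(C[C@@H](OC(=O)/C(C)=C\C)[C@@H]12)O3 | intermediate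
27 | (4S,6R,7S,8R,10S)-8-[(Z)-2-methylbut-2-enoyloxy]-15-hydroxy-1-oxo-3,10-epoxygermacra-2,11(13)-dien-12,6-olide | C=C1C(=O)O[C@@H]2C[C@@H](CO)C3=CC(=O)[C@](C)(C[C@@H](OC(=O)/C(C)=C\C)[C@@H]12)O3 | target

**Step count and risks**
Total: 13 steps. Longest linear sequence: 11 steps (7 to 27 through steps 3–13; the branch from 1 joins at step 5 and is equally long).

The three steps most likely to fail:

Step 11 (macrocyclising allylation). Oligomerisation may compete with ring closure. The facial selectivity at C7 and the C8 configuration rest on a chair model that the ring strain of the forming nine-membered ring could override. The chromium alkoxide could also shift the lactone to O8. The fallback replaces the metal-templated closed transition state by a Lewis-acid-promoted open one, which should give the 8R alcohol directly. It sets out from 20: Pd(PPh3)4-catalysed stannylation with Bu3SnSnBu3 gives the allylstannane F1. OsO4/NaIO4 cleavage of the prenyl group gives the stannyl aldehyde F2. BF3·OEt2 in CH2Cl2 at −78 °C under high dilution then closes the ring by an intramolecular allylstannane addition through an open antiperiplanar transition state (syn-selective) to the 8R alcohol F3. Yamaguchi esterification of F3 with angelic acid (2,4,6-trichlorobenzoyl chloride, Et3N, DMAP, toluene, rt, retention at C8) comes back to the route at 26.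

Step 12 (Mitsunobu inversion). C8 is flanked by the ring carbon C7 and a neopentyl-like C9, so elimination, retention through participation of the lactone carbonyl, or phosphine addition to the α-methylene lactone may win. The fallback inverts C8 by oxidation and reduction instead of substitution. It sets out from 24: Dess–Martin periodinane with NaHCO3 gives the C8 ketone F4. Reduction at −78 °C with NaBH4/CeCl3, or with a CBS oxazaborolidine and BH3·SMe2 if substrate control is poor, delivers hydride to the α-face and gives the 8R alcohol already called F3 above. This is angeloylated under the Yamaguchi conditions given there and comes back at 26.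

Step 5 (acetylide addition to the dioxolanone). The carbonyl sits next to a quaternary centre, and early collapse of the tetrahedral alkoxide would expose the ynone to a second acetylide. The fallback changes the acyl donor. It sets out from 6: Me2AlN(OMe)Me (from AlMe3 and MeNH(OMe)·HCl, CH2Cl2, 0 °C) opens the dioxolanone with loss of pivalaldehyde to the Weinreb amide F5. After deprotonation of its hydroxyl with i-PrMgCl, the lithium acetylide 12 adds once (stable chelated adduct), and aqueous work-up comes back to the route at 14.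

**Further compounds**
F1 | step 11 | (2S)-5-[(2S)-1-[(tert-butyldiphenylsilyl)oxy]-3-{(2R)-5-oxo-4-[(tributylstannyl)methyl]-2,5-dihydrofuran-2-yl}propan-2-yl]-2-methyl-2-(3-methylbut-2-en-1-yl)furan-3(2H)-one | CC(C)=CC[C@]1(C)OC(=CC1=O)[C@H](CO[Si](c2ccccc2)(c2ccccc2)C(C)(C)C)C[C@H]3OC(=O)C(C[Sn](CCCC)(CCCC)CCCC)=C3
F2 | step 11 | {(2S)-5-[(2S)-1-[(tert-butyldiphenylsilyl)oxy]-3-{(2R)-5-oxo-4-[(tributylstannyl)methyl]-2,5-dihydrofuran-2-yl}propan-2-yl]-2-methyl-3-oxo-2,3-dihydrofuran-2-yl}acetaldehyde | O=CC[C@]1(C)OC(=CC1=O)[C@H](CO[Si](c2ccccc2)(c2ccccc2)C(C)(C)C)C[C@H]3OC(=O)C(C[Sn](CCCC)(CCCC)CCCC)=C3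
F3 | step 11 | (4S,6R,7R,8R,10S)-15-[(tert-butyldiphenylsilyl)oxy]-8-hydroxy-1-oxo-3,10-epoxygermacra-2,11(13)-dien-12,6-olide | C=C1C(=O)O[C@@H]2C[C@@H](CO[Si](c4ccccc4)(c4ccccc4)C(C)(C)C)C3=CC(=O)[C@](C)(C[C@@H](O)[C@@H]12)O3
F4 | step 12 | (4S,6R,7S,10S)-15-[(tert-butyldiphenylsilyl)oxy]-1,8-dioxo-3,10-epoxygermacra-2,11(13)-dien-12,6-olide | C=C1C(=O)O[C@@H]2C[C@@H](CO[Si](c4ccccc4)(c4ccccc4)C(C)(C)C)C3=CC(=O)[C@](C)(CC(=O)[C@@H]12)O3
F5 | step 5 | (2S)-2-hydroxy-N-methoxy-N,2,5-trimethylhex-4-enamide | CC(C)=CC[C@](C)(O)C(=O)N(C)OC
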